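**Retrosynthetic overview**
1. Target ⇒ (remove the phenol MOM ether and the two acetates) all-cis diol ⇒ 1-methyl-2-tetralone. C1 and C2 are set together by a dynamic kinetic hydrogenation.
2. 1-Methyl-2-tetralone ⇒ 3-substituted 7-oxygenated indan-1-one + diazoethane. A one-carbon ring expansion by 1,2-aryl shift makes the C8a–C1 bond and the six-membered ring, which is formed last.
3. Indanone ⇒ aryl propargyl alcohol. A rhodium-catalysed isomerisation/C–H cyclisation closes the five-membered ring, formed first on the bought benzene ring, and sets C4.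
4. Propargyl alcohol ⇒ protected salicylaldehyde (3-bromophenol + formaldehyde + bromomethyl acetate) + chiral C10 acetylide.
5. Acetylide ⇒ vinyl bromide + (S)-secondary boronate from 6-methylhepta-1,5-diene. A copper-catalysed Markovnikov protoboration sets C11.

Assumption: 6-methylhepta-1,5-diene is taken as a catalogue chemical, the ligand antipode named in step 4 is the one expected by analogy (the mirror-image ligand is used if a test run shows the opposite sense), the catalyst antipodes that lead to 19 and 23 are assigned by test runs, and atom labels follow the tetralin numbering of the target (C1 methyl-bearing, C2 acetoxy, C4 side chain, C8 phenol, C11 side-chain stereocentre, C19 benzylic CH2O).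

Step 1
Reactants: 1 3-bromophenol; 2 formaldehyde (charged as paraformaldehyde)
Product: 4 4-bromo-2-hydroxybenzaldehyde, via 5-bromo-2-(hydroxymethyl)phenol 3 (not isolated)
Conditions: MgCl2 (1.5 equiv), Et3N (3.8 equiv), (CH2O)n (6 equiv), MeCN, reflux; 1 M HCl work-up
Reagents that add atoms: none
Why: Casnati–Skattebøl ortho-formylation: the magnesium phenoxide delivers formaldehyde only ortho to oxygen, the less hindered ortho site (para to bromine) reacts to give 3, and a second formaldehyde oxidises its benzylic alkoxide by hydride transfer.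

Step 2
Reactants: 4 4-bromo-2-hydroxybenzaldehyde
Product: 5 4-bromo-2-(methoxymethoxy)benzaldehyde
Conditions: MOMCl (1.3 equiv), i-Pr2NEt (1.6 equiv), CH2Cl2, 0 °C to rt
Reagents that add atoms: chloromethyl methyl ether (MOMCl), COCCl
Why: Standard O-alkylation to the formaldehyde acetal (MOM protection); a free ortho-hydroxyl would add to the conjugated ynone formed in step 7 and be O-ethylated by diazoethane in step 8, and the acetal oxygen later serves as the chelating site for scandium.

Step 3
Reactants: 5 4-bromo-2-(methoxymethoxy)benzaldehyde; 6 bromomethyl acetate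
Product: 8 [4-formyl-3-(methoxymethoxy)phenyl]methyl acetate, via (acetoxymethyl)zinc bromide 7 (not isolated)
Conditions: 6, Zn dust, LiCl, THF, 0 to 25 °C; then 5, Pd(OAc)2 (2 mol %), SPhos (4 mol %), THF, 25–40 °C
Reagents that add atoms: none
Why: Negishi coupling: zinc inserts into the activated C–Br bond of 6, the weakly nucleophilic α-acyloxy organozinc 7 leaves the aldehyde alone, and the para-formyl aryl bromide adds readily to zerovalent palladium, so C19 arrives already oxygenated and acetate-protected.

Step 4
Reactants: 9 6-methylhepta-1,5-diene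
Product: 10 4,4,5,5-tetramethyl-2-[(2S)-6-methylhept-5-en-2-yl]-1,3,2-dioxaborolane
Conditions: CuCl (5 mol %), (R,R,R,R)-ANIPE·HCl (bulky C2-symmetric NHC precursor, 5.5 mol %), NaOt-Bu (20 mol %), B2pin2 (1.2 equiv), MeOH (2 equiv), hexane, rt
Reagents that add atoms: bis(pinacolato)diboron (B2pin2), CC1(C)OB(OC1(C)C)B1OC(C)(C)C(C)(C)O1
Why: Copper-catalysed enantioselective Markovnikov protoboration of an α-olefin: Cu–Bpin adds only to the terminal alkene, the bulky NHC steers boron to the internal carbon on one face, and methanol cleaves the C–Cu bond, which sets C11 as S while the trisubstituted alkene stays inert.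

Step 5
Reactants: 10 (S)-secondary pinacol boronate; 11 bromoethene (vinyl bromide)
Product: 15 (3S)-2-bromo-3,7-dimethylocta-1,6-diene, via 1-bromo-1-lithioethene 12 (not isolated), via lithium alkenylboronate complex 13 (not isolated), via iodo bromo boronic ester 14 (not isolated)
Conditions: 11, LiN(i-Pr)2, THF/Et2O/pentane, −110 °C; 10, −110 to −78 °C; I2, THF, −78 °C; NaOMe, MeOH, −78 °C to rt
Reagents that add atoms: none
Why: Zweifel-type olefination: iodine activates the bromovinyl group of 13, the secondary alkyl group shifts from boron to carbon (1,2-metallate rearrangement) with retention at C11 to give 14, and methoxide triggers anti elimination of boron and iodine.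

Step 6
Reactants: 15 (3S)-2-bromo-3,7-dimethylocta-1,6-diene; 8 [4-formyl-3-(methoxymethoxy)phenyl]methyl acetate
Product: 17 {4-[(4S)-1-hydroxy-4,8-dimethylnon-7-en-2-yn-1-yl]-3-(methoxymethoxy)phenyl}methyl acetate (both carbinol epimers), via lithium acetylide 16 (not isolated)
Conditions: 15, LiN(i-Pr)2 (2.0 equiv), THF, −78 to 0 °C; then 8, −78 °C; H2O quench
Reagents that add atoms: none
Why: The amide base is used twice (dehydrobromination, then deprotonation) to give acetylide 16, which adds to the aldehyde far faster than to the acetate at −78 °C (carbonyl 1,2-addition); the new carbinol centre is uncontrolled and is erased in step 7.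

Step 7
Reactants: 17 propargylic alcohol
Product: 19 [(3S)-7-(methoxymethoxy)-3-[(2S)-6-methylhept-5-en-2-yl]-1-oxo-2,3-dihydro-1H-inden-5-yl]methyl acetate, via ynone 18 (not isolated)
Conditions: [Rh(OH)(cod)]2 (2.5 mol %), SEGPHOS (5.5 mol %, antipode giving 3S), 1,4-dioxane, 60 °C
Reagents that add atoms: none
Why: Rhodium-catalysed isomerisation of an α-arylpropargyl alcohol to an indanone: β-hydride elimination of the rhodium alkoxide gives 18 and Rh–H, hydrorhodation and a 1,4-rhodium shift move the metal to the only free ortho C–H, and the aryl–rhodium adds intramolecularly to the enone face chosen by the chiral bisphosphine, which sets C4 (indanone C3) as S.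

Step 8
Reactants: 19 indanone; 20 N-ethyl-N-nitrosourea
Product: 22 (4S)-6-(acetoxymethyl)-8-(methoxymethoxy)-1-methyl-4-[(2S)-6-methylhept-5-en-2-yl]-3,4-dihydronaphthalen-2(1H)-one (mixture of C1 epimers), via diazoethane 21 (not isolated)
Conditions: 20, 40% aq KOH, Et2O, 0 °C, ethereal 21 dried over KOH pellets; added slowly (1.3 equiv) to 19, Sc(OTf)3 (10 mol %), toluene/CH2Cl2, −78 to −20 °C
Reagents that add atoms: none
Why: Proposed new method: trivalent scandium binds the ketone oxygen and the neighbouring C7 aryl-acetal oxygen of 19 as a six-membered chelate, which activates this otherwise sluggish, donor-substituted aryl ketone toward addition of the non-stabilised diazoalkane 21; in the adduct the electron-rich aryl carbon C7a (ortho-oxygen, para-alkyl) migrates antiperiplanar to the departing N2 in preference to the C2 methylene (1,2-aryl shift, Tiffeneau–Demjanov-type ring expansion), forming the C8a–C1 bond and the six-membered ring; the product ketone can no longer chelate, so a second insertion is disfavoured; the closest known reaction types are the Sc(OTf)3-catalysed one-carbon homologation of simple cycloalkanones with substituted diazomethanes and the BF3-promoted Me3SiCHN2 expansion of benzo-fused ketones, neither shown for diazoethane on 7-oxygenated indan-1-ones; C1 forms as an epimer mixture that step 9 converges.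

Step 9
Reactants: 22 1-methyl-2-tetralone (C1 epimers)
Product: 23 (1R,2S,4S)-6-(hydroxymethyl)-8-(methoxymethoxy)-1-methyl-4-[(2S)-6-methylhept-5-en-2-yl]-1,2,3,4-tetrahydronaphthalen-2-ol
Conditions: RuCl2(xylbinap)(daipen) (1 mol %, ligands of like configuration, the substrate-matched enantiomer giving 1R,2S), KOt-Bu (20 mol %), H2 (20 atm), degassed i-PrOH, 25 °C
Reagents that add atoms: none
Why: Noyori-type ketone hydrogenation under dynamic kinetic resolution: alkoxide interconverts the C1 epimers through the aryl-conjugated enolate; only the 1R epimer (methyl pseudoaxial because of the peri OMOM group, side chain pseudoequatorial) has an open face, so outer-sphere hydride transfer anti to the methyl gives the all-cis 1R,2S alcohol, whereas the 1S epimer is shielded on both faces by the methyl and the pseudoaxial C4 chain; the C=C bond is untouched and the primary acetate is transesterified by i-PrOH.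

Step 10
Reactants: 23 diol
Product: 24 (1R,2S,4S)-6-(acetoxymethyl)-8-(methoxymethoxy)-1-methyl-4-[(2S)-6-methylhept-5-en-2-yl]-1,2,3,4-tetrahydronaphthalen-2-yl acetate
Conditions: Ac2O (3 equiv), pyridine, DMAP (5 mol %), CH2Cl2, rt
Reagents that add atoms: acetic anhydride, CC(=O)OC(C)=O
Why: DMAP-catalysed esterification of the primary and the equatorial secondary alcohol in one operation; no stereocentre is touched and the masked phenol cannot be acylated.

Step 11
Reactants: 24 diacetate MOM ether
Product: 25 (1R,2S,4S)-6-(acetoxymethyl)-8-hydroxy-1-methyl-4-[(2S)-6-methylhept-5-en-2-yl]-1,2,3,4-tetrahydronaphthalen-2-yl acetate (CNP0210401.2)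
Conditions: NaHSO4·SiO2, CH2Cl2, rt
Reagents that add atoms: none
Why: Mild heterogeneous acid hydrolysis of the aryl formaldehyde acetal, selective for phenolic MOM ethers; both acetates, the trisubstituted alkene and all four stereocentres are unaffected.

**Compound list**
1 | 3-bromophenol | Oc1cccc(Br)c1 | starting material
2 | formaldehyde (as paraformaldehyde) | C=O | starting material
3 | 5-bromo-2-(hydroxymethyl)phenol (magnesium salt in the flask) | OCc1ccc(Br)cc1O | intermediate
4 | 4-bromo-2-hydroxybenzaldehyde | O=Cc1ccc(Br)cc1O | intermediate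
5 | 4-bromo-2-(methoxymethoxy)benzaldehyde | COCOc1cc(Br)ccc1C=O | intermediate
6 | bromomethyl acetate | CC(=O)OCBr | starting material
7 | (acetoxymethyl)zinc bromide | CC(=O)OC[Zn]Br | intermediate
8 | [4-formyl-3-(methoxymethoxy)phenyl]methyl acetate | CC(=O)OCc1ccc(C=O)c(OCOC)c1 | intermediate
9 | 6-methylhepta-1,5-diene | C=CCCC=C(C)C | starting material
10 | 4,4,5,5-tetramethyl-2-[(2S)-6-methylhept-5-en-2-yl]-1,3,2-dioxaborolane | CC1(C)OB(OC1(C)C)[C@@H](C)CCC=C(C)C | intermediate
11 | bromoethene (vinyl bromide) | C=CBr | starting material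
12 | 1-bromo-1-lithioethene | [Li]C(Br)=C | intermediate
13 | lithium (1-bromoethenyl)[(2S)-6-methylhept-5-en-2-yl](pinacolato)borate | [Li+].C=C(Br)[B-]1(OC(C)(C)C(C)(C)O1)[C@@H](C)CCC=C(C)C | intermediate
14 | 2-[(3S)-2-bromo-1-iodo-3,7-dimethyloct-6-en-2-yl]-4,4,5,5-tetramethyl-1,3,2-dioxaborolane (configuration at C2 not relevant) | ICC(Br)(B1OC(C)(C)C(C)(C)O1)[C@@H](C)CCC=C(C)C | intermediate
15 | (3S)-2-bromo-3,7-dimethylocta-1,6-diene | C=C(Br)[C@@H](C)CCC=C(C)C | intermediate
16 | lithium (3S)-3,7-dimethyloct-6-en-1-yn-1-ide | [Li]C#C[C@@H](C)CCC=C(C)C | intermediate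
17 | {4-[(4S)-1-hydroxy-4,8-dimethylnon-7-en-2-yn-1-yl]-3-(methoxymethoxy)phenyl}methyl acetate (carbinol epimers) | CC(=O)OCc1ccc(C(O)C#C[C@@H](C)CCC=C(C)C)c(OCOC)c1 | intermediate
18 | {4-[(4S)-4,8-dimethylnon-7-en-2-ynoyl]-3-(methoxymethoxy)phenyl}methyl acetate | CC(=O)OCc1ccc(C(=O)C#C[C@@H](C)CCC=C(C)C)c(OCOC)c1 | intermediate
19 | [(3S)-7-(methoxymethoxy)-3-[(2S)-6-methylhept-5-en-2-yl]-1-oxo-2,3-dihydro-1H-inden-5-yl]methyl acetate | CC(=O)OCc1cc(OCOC)c2c(c1)[C@H]([C@@H](C)CCC=C(C)C)CC2=O | intermediate
20 | N-ethyl-N-nitrosourea | CCN(N=O)C(N)=O | starting material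
21 | diazoethane | CC=[N+]=[N-] | intermediate
22 | (4S)-6-(acetoxymethyl)-8-(methoxymethoxy)-1-methyl-4-[(2S)-6-methylhept-5-en-2-yl]-3,4-dihydronaphthalen-2(1H)-one (C1 epimers) | CC(=O)OCc1cc(OCOC)c2c(c1)[C@H]([C@@H](C)CCC=C(C)C)CC(=O)C2C | intermediate
23 | (1R,2S,4S)-6-(hydroxymethyl)-8-(methoxymethoxy)-1-methyl-4-[(2S)-6-methylhept-5-en-2-yl]-1,2,3,4-tetrahydronaphthalen-2-ol | OCc1cc(OCOC)c2c(c1)[C@H]([C@@H](C)CCC=C(C)C)C[C@H](O)[C@@H]2C | intermediate
24 | (1R,2S,4S)-6-(acetoxymethyl)-8-(methoxymethoxy)-1-methyl-4-[(2S)-6-methylhept-5-en-2-yl]-1,2,3,4-tetrahydronaphthalen-2-yl acetate | CC(=O)OCc1cc(OCOC)c2c(c1)[C@H]([C@@H](C)CCC=C(C)C)C[C@H](OC(C)=O)[C@@H]2C | intermediate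
25 | (1R,2S,4S)-6-(acetoxymethyl)-8-hydroxy-1-methyl-4-[(2S)-6-methylhept-5-en-2-yl]-1,2,3,4-tetrahydronaphthalen-2-yl acetate | CC(=O)OCc1cc(O)c2c(c1)[C@H]([C@@H](C)CCC=C(C)C)C[C@H](OC(C)=O)[C@@H]2C | target

Total steps: 11. Longest linear sequence: 9 (steps 1, 2, 3, 6, 7, 8, 9, 10, 11).

**Three steps most likely to fail**

**Step 8 (the proposed new ring expansion).**
- Risks: slow addition to the deactivated ketone, methylene instead of aryl migration, epoxide formation, or a second insertion into 22.
- Fallback with known chemistry, setting out from 19. Wittig olefination (EtPPh3Br, KOt-Bu, THF, 0 °C to rt) gives [(1E,3S)-1-ethylidene-7-(methoxymethoxy)-3-[(2S)-6-methylhept-5-en-2-yl]-2,3-dihydro-1H-inden-5-yl]methyl acetate F1.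
- PhI(OH)OTs in 95% MeOH (0 °C to rt) then effects the established trivalent-iodine oxidative rearrangement of 1-alkylidene benzocycloalkanes: electrophilic addition, 1,2-aryl shift, then hydrolysis of the ketal.
- The electron-rich styrene reacts ahead of the isolated alkene. This comes back to the route at 22.

**Step 7 (rhodium cascade).**
- Risks: ligand control may be eroded by the adjacent C11 centre, and ynone 18 may be diverted by isomerisation or simple reduction.
- Fallback setting out from 8 and 15; it replaces steps 6 and 7. Imine-directed ortho C–H borylation of 8 ([Ir(OMe)(cod)]2, t-BuNH2 as transient director, B2pin2, THF, 80 °C, aqueous work-up) gives [4-formyl-3-(methoxymethoxy)-5-(4,4,5,5-tetramethyl-1,3,2-dioxaborolan-2-yl)phenyl]methyl acetate F2.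
- Suzuki–Miyaura coupling with 15 (PdCl2(dppf), K3PO4, dioxane/H2O, 60 °C) gives {3-[(3S)-3,7-dimethylocta-1,6-dien-2-yl]-4-formyl-5-(methoxymethoxy)phenyl}methyl acetate F3.
- Enantioselective intramolecular hydroacylation of the 1,1-disubstituted alkene ([Rh(cod)2]BF4, whichever BINAP enantiomer leads to the 3S indanone, acetone, rt) closes the five-membered ring, sets C4, and comes back at 19.

**Step 9 (dynamic kinetic hydrogenation).**
- Risk: C1 epimerisation may be slow because the planar enolate suffers peri strain.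
- Fallback setting out from 22. Equilibration with DBU (CH2Cl2, rt) and chromatographic separation, with recycling of the 1S epimer, give (1R,4S)-6-(acetoxymethyl)-8-(methoxymethoxy)-1-methyl-4-[(2S)-6-methylhept-5-en-2-yl]-3,4-dihydronaphthalen-2(1H)-one F4.
- Substrate-controlled reduction with LiBH(s-Bu)3 (THF, −78 °C, hydride anti to the pseudoaxial methyl) gives (1R,2S,4S)-6-(acetoxymethyl)-8-(methoxymethoxy)-1-methyl-4-[(2S)-6-methylhept-5-en-2-yl]-1,2,3,4-tetrahydronaphthalen-2-ol F5.
- Acetylation (Ac2O, pyridine, DMAP) comes back to the route at 24.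

Further compounds
F1 | step 8 | [(1E,3S)-1-ethylidene-7-(methoxymethoxy)-3-[(2S)-6-methylhept-5-en-2-yl]-2,3-dihydro-1H-inden-5-yl]methyl acetate | CC(=O)OCc1cc(OCOC)c2c(c1)[C@H]([C@@H](C)CCC=C(C)C)C/C2=C\C
F2 | step 7 | [4-formyl-3-(methoxymethoxy)-5-(4,4,5,5-tetramethyl-1,3,2-dioxaborolan-2-yl)phenyl]methyl acetate | CC(=O)OCc1cc(OCOC)c(C=O)c(c1)B1OC(C)(C)C(C)(C)O1
F3 | step 7 | {3-[(3S)-3,7-dimethylocta-1,6-dien-2-yl]-4-formyl-5-(methoxymethoxy)phenyl}methyl acetate | CC(=O)OCc1cc(OCOC)c(C=O)c(c1)C(=C)[C@@H](C)CCC=C(C)C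
F4 | step 9 | (1R,4S)-6-(acetoxymethyl)-8-(methoxymethoxy)-1-methyl-4-[(2S)-6-methylhept-5-en-2-yl]-3,4-dihydronaphthalen-2(1H)-one | CC(=O)OCc1cc(OCOC)c2c(c1)[C@H]([C@@H](C)CCC=C(C)C)CC(=O)[C@@H]2C
F5 | step 9 | (1R,2S,4S)-6-(acetoxymethyl)-8-(methoxymethoxy)-1-methyl-4-[(2S)-6-methylhept-5-en-2-yl]-1,2,3,4-tetrahydronaphthalen-2-ol | CC(=O)OCc1cc(OCOC)c2c(c1)[C@H]([C@@H](C)CCC=C(C)C)C[C@H](O)[C@@H]2C
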